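The synthesis rests on cutting the five-membered lactone ring (O–C6–C7–C11–C12) at C7–C8 and C11–C13. One three-component operation adds a C8 acyl-anion equivalent to C7 of a C6-substituted butenolide and aminomethylates the resulting enolate at C11, so the trans C6/C7 pattern and the latent exocyclic C11=C13 methylene of the target arise together. The precursors are the silylated (S)-hydroxymethylbutenolide, a 1,3-dithiane carrying the C9–C10 allyl unit with a protected C14 oxygen, and dimethylmethyleneammonium iodide. Later, C8 is reduced and acylated, a C1–C4 unit is joined at C5, and the ten-membered ring is closed by metathesis at C1=C10.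

Key step: step 4

Remark (numbering): ten-membered ring C1–C10 with C1=C10; C15 is the hydroxymethyl carbon on C4, C14 the ester carbon on C10; C11, C12 and C13 are the lactone α-carbon, carbonyl and methylene.

Remark (design): in 11 the nitrogen on C13 is cis to the C5 arm across the lactone, so a C5 sulfonate or halide could be captured by nitrogen in a six-membered ring. The amine is therefore held as its N–borane complex from step 6 to step 12, the span in which C5 is made electrophilic.

Remark (assumption): (R)-2-methylbutanoic acid, hex-5-enoyl chloride and (S)-4-benzyloxazolidin-2-one are taken as purchased.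

Step 1
Reactants: 1 (S)-5-(hydroxymethyl)furan-2(5H)-one
Product: 2 (S)-5-(tert-butyldiphenylsilyloxymethyl)furan-2(5H)-one
Conditions: TBDPSCl, imidazole, CH2Cl2, 0 °C to rt
Reagents that add atoms: tert-butyl(chloro)diphenylsilane, CC(C)(C)[Si](Cl)(c1ccccc1)c1ccccc1
Why: Imidazole-mediated silylation of the primary alcohol is routine and does not touch the C6 stereocentre, and the bulky silyl ether later blocks one face of the butenolide.

Step 2
Reactants: 3 1,3-dithiane; 4 3-chloro-2-(chloromethyl)prop-1-ene
Product: 6 2-[2-(chloromethyl)prop-2-enyl]-1,3-dithiane, via 2-lithio-1,3-dithiane 5 (not isolated)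
Conditions: n-BuLi, THF, −30 °C; then added to 4 (3 equiv), THF, −78 to 0 °C
Reagents that add atoms: none
Why: Corey–Seebach alkylation, in which the dithiane anion displaces one allylic chloride by SN2, and inverse addition to an excess of the dichloride suppresses double alkylation (the product is less acidic than 1,3-dithiane, so it is not deprotonated).

Step 3
Reactants: 6 2-[2-(chloromethyl)prop-2-enyl]-1,3-dithiane
Product: 7 2-[2-(4-methoxybenzyloxymethyl)prop-2-enyl]-1,3-dithiane
Conditions: 4-MeOC6H4CH2OH, NaH, Bu4NI (cat.), THF, 0 °C to rt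
Reagents that add atoms: 4-methoxybenzyl alcohol, COc1ccc(CO)cc1
Why: Williamson ether synthesis on a reactive allylic chloride, where direct and allylically transposed displacement give the same product because the allyl unit is symmetric.

Step 4
Reactants: 7 2-[2-(4-methoxybenzyloxymethyl)prop-2-enyl]-1,3-dithiane; 2 (S)-5-(tert-butyldiphenylsilyloxymethyl)furan-2(5H)-one; 8 dimethylmethyleneammonium iodide
Product: 11 (3R,4S,5S)-5-(tert-butyldiphenylsilyloxymethyl)-3-(dimethylaminomethyl)-4-{2-[2-(4-methoxybenzyloxymethyl)prop-2-enyl]-1,3-dithian-2-yl}oxolan-2-one, via lithiated dithiane 9 (not isolated), via lithium lactone enolate 10 (not isolated)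
Conditions: 7, n-BuLi, THF, −30 °C; (Me2N)3PO, −78 °C; 2, −78 °C; then 8, −78 °C to rt
Reagents that add atoms: none
Why: The 2-lithiodithiane 9, loosened to a solvent-separated ion pair by (Me2N)3PO, adds in Michael fashion to C7 of butenolide 2 to give lithium enolate 10, which is C-alkylated at C11 by the iminium ion of 8 (Mannich reaction), so C7–C8 and C11–C13 form in one flask. The closest known reaction type is the tandem conjugate addition–enolate trapping of sulfur-stabilised acyl-anion equivalents on γ-substituted butenolides, used to make trans,trans-disubstituted lactones. No ring is closed. The C7 stereocentre is set by the C6 stereocentre of 2, the nucleophile entering anti to the bulky silyloxymethyl arm (C5), and the C11 stereocentre is set by C7, the iminium approaching the enolate face opposite the new dithianyl group. The step needs 1,4-addition to win over 1,2-addition and over γ-deprotonation of the butenolide, which the soft, hindered thioacetal anion, the polar additive and −78 °C should secure, while facial control comes from the tert-butyldiphenylsilyl ether.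

Step 5
Reactants: 11 the three-component lactone
Product: 12 C8 ketone: lactone of 11 (C6, C7, C11 unchanged) carrying a 3-(4-methoxybenzyloxymethyl)but-3-enoyl group on C7
Conditions: PhI(OCOCF3)2, CF3CO2H (1.1 equiv), MeCN–H2O 9:1, 0 °C; cold NaHCO3 wash, used at once
Reagents that add atoms: water, O
Why: Oxidative dethioacetalisation with a hypervalent iodine reagent, sulfur being oxidised far faster than the alkene or the anisyl ring while the protonated amine is inert to the oxidant; no stereocentre changes and the base-sensitive β,γ-unsaturated ketone is carried on at once.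

Step 6
Reactants: 12 C8 ketone
Product: 13 (8R)-alcohol as the N–borane complex of the dimethylamino group (C6, C7, C11 as in 11)
Conditions: BH3·SMe2 (1.0 equiv), CH2Cl2, −78 °C; then (S)-2-methyl-CBS-oxazaborolidine (0.3 equiv), catecholborane, −78 to −40 °C; MeOH
Reagents that add atoms: borane–dimethyl sulfide, C[S+](C)[BH3-]
Why: Corey–Bakshi–Shibata reduction, in which the first equivalent of borane ties up the basic nitrogen as a stable N–BH3 adduct (removing the base that could conjugate the enone or bind the catalyst) and the (S)-oxazaborolidine then delivers hydride from catecholborane with the branched C7 side as the large group, which should give the 8R alcohol under reagent control while catecholborane at low temperature leaves the alkene alone.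

Step 7
Reactants: 13 (8R)-alcohol N–borane; 14 (R)-2-methylbutanoic acid
Product: 15 (8R)-(R)-2-methylbutanoate, still the C5 silyl ether, C14 PMB ether and N–borane
Conditions: DCC, DMAP, CH2Cl2, 0 °C to rt
Reagents that add atoms: none
Why: Steglich esterification acylates the C8 oxygen without touching the C8–O bond, so the 8R configuration is retained, and the α-alkyl acid carries no group that would favour racemisation.

Step 8
Reactants: 15 C8 ester silyl ether
Product: 16 C5 primary alcohol (C8 ester, C14 PMB ether, N–borane)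
Conditions: Bu4NF, AcOH, THF, 0 °C to rt
Reagents that add atoms: none
Why: Fluoride-induced desilylation, buffered with acetic acid so that the esters and the N–borane stay intact and no acyl shift from O8 to O5 is provoked.

Step 9
Reactants: 17 (S)-4-benzyloxazolidin-2-one; 18 hex-5-enoyl chloride
Product: 19 (S)-4-benzyl-3-(hex-5-enoyl)oxazolidin-2-one
Conditions: Et3N, DMAP (cat.), CH2Cl2, 0 °C to rt
Reagents that add atoms: none
Why: N-Acylation of the oxazolidinone with an acid chloride under amine/DMAP catalysis is a standard way to load the auxiliary.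

Step 10
Reactants: 16 C5 primary alcohol; 19 (S)-4-benzyl-3-(hex-5-enoyl)oxazolidin-2-one
Product: 22 (4R)-alkylated imide: C5 bonded to the α-carbon (C4) of the hexenoyl imide, via C5 triflate 20 (not isolated), via sodium imide enolate 21 (not isolated)
Conditions: 16, Tf2O, 2,6-lutidine, CH2Cl2, −78 °C; 19 (2.5 equiv), NaN(SiMe3)2, THF, −78 °C; combined, −78 to −40 °C
Reagents that add atoms: none
Why: Evans asymmetric alkylation, in which the chelated sodium Z-enolate is attacked by the primary triflate on the face away from the benzyl group, setting C4 as R; the triflate is reactive enough at low temperature for this soft imide enolate to leave lactone and ester untouched, and the N–borane prevents capture of C5 by nitrogen.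

Step 11
Reactants: 22 alkylated imide
Product: 23 (4R)-C15 primary alcohol, acyclic diene with N–borane
Conditions: NaBH4, THF–H2O, 0 °C to rt
Reagents that add atoms: none
Why: Borohydride reduction of the activated exocyclic imide carbonyl (reductive auxiliary removal) is faster than attack on the γ-lactone or the hindered ester, gives the C15 alcohol directly without affecting C4, and returns the oxazolidinone.

Step 12
Reactants: 23 C15 alcohol diene N–borane
Product: 25 ten-membered carbocycle with ring-cis C1=C10, C14 PMB ether, C15 alcohol, free dimethylamine, via ammonium tosylate diene 24 (not isolated)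
Conditions: TsOH·H2O (1.1 equiv), MeOH, 45 °C; evaporate; second-generation Grubbs catalyst RuCl2(=CHPh)(PCy3)(H2IMes) (10 mol %), ClCH2CH2Cl, 1 mM, 75 °C; NaHCO3 wash
Reagents that add atoms: none
Why: Acid methanolysis removes the borane and leaves the amine as its tosylate, which cannot bind ruthenium, and ring-closing metathesis then joins the terminal C1 olefin to the 1,1-disubstituted C10 olefin with loss of ethene, the ten-membered ring favouring the ring-cis trisubstituted alkene (E by descriptor) that the target needs.

Step 13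
Reactants: 25 ring PMB ether
Product: 26 C14/C15 diol (C14 allylic alcohol)
Conditions: TsOH·H2O (1.05 equiv), then DDQ, CH2Cl2–H2O, 0 °C; NaHCO3 wash
Reagents that add atoms: none
Why: Oxidative cleavage of the 4-methoxybenzyl ether by DDQ through the benzylic oxocarbenium ion, run on the ammonium salt so that the amine cannot be dehydrogenated.

Step 14
Reactants: 26 diol
Product: 27 C14 enal
Conditions: MnO2, CH2Cl2, rt
Reagents that add atoms: none
Why: MnO2 oxidises the allylic C14 alcohol selectively over the saturated C15 alcohol, and the ring holds the enal geometry.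

Step 15
Reactants: 27 enal
Product: 28 C14 carboxylic acid (amino acid)
Conditions: NaClO2, NaH2PO4, 2-methylbut-2-ene, t-BuOH–H2O, 0 °C to rt
Reagents that add atoms: sodium chlorite, [Na+].[O-]Cl=O
Why: Pinnick oxidation converts the enal to the acid under weakly acidic conditions in which the amine is protonated, with 2-methylbut-2-ene scavenging hypochlorite.

Step 16
Reactants: 28 amino acid
Product: 30 CNP0141952.3, via trimethylammonium methyl ester iodide 29 (not isolated)
Conditions: MeI (excess), KHCO3, DMF, rt
Reagents that add atoms: iodomethane, CI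
Why: Iodomethane alkylates the carboxylate to the methyl ester and quaternises the amine, and bicarbonate then triggers E1cB loss of trimethylamine from the β-ammonium lactone (Hofmann-type elimination of a Mannich base), unveiling the C11=C13 methylene without touching the free C15 alcohol.

Compound list
1 | (S)-5-(hydroxymethyl)furan-2(5H)-one | OC[C@H]1OC(=O)C=C1 | starting material
2 | (S)-5-(tert-butyldiphenylsilyloxymethyl)furan-2(5H)-one | O=C1C=C[C@@H](CO[Si](c2ccccc2)(c2ccccc2)C(C)(C)C)O1 | intermediate
3 | 1,3-dithiane | C1CSCSC1 | starting material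
4 | 3-chloro-2-(chloromethyl)prop-1-ene | ClCC(=C)CCl | starting material
5 | 2-lithio-1,3-dithiane | [Li]C1SCCCS1 | intermediate (not isolated)
6 | 2-[2-(chloromethyl)prop-2-enyl]-1,3-dithiane | C=C(CCl)CC1SCCCS1 | intermediate
7 | 2-[2-(4-methoxybenzyloxymethyl)prop-2-enyl]-1,3-dithiane | C=C(COCc1ccc(OC)cc1)CC1SCCCS1 | intermediate
8 | dimethylmethyleneammonium iodide | C=[N+](C)C.[I-] | starting material
9 | 2-lithio-2-[2-(4-methoxybenzyloxymethyl)prop-2-enyl]-1,3-dithiane | [Li]C1(CC(=C)COCc2ccc(OC)cc2)SCCCS1 | intermediate (not isolated)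
10 | lithium enolate of the conjugate adduct (C7 dithianyl anti to the C5 arm) | [Li]OC=1O[C@H](CO[Si](c2ccccc2)(c2ccccc2)C(C)(C)C)[C@@H](C2(CC(=C)COCc3ccc(OC)cc3)SCCCS2)C=1 | intermediate (not isolated)
11 | (3R,4S,5S)-5-(tert-butyldiphenylsilyloxymethyl)-3-(dimethylaminomethyl)-4-{2-[2-(4-methoxybenzyloxymethyl)prop-2-enyl]-1,3-dithian-2-yl}oxolan-2-one (trans,trans) | O=C1O[C@H](CO[Si](c2ccccc2)(c2ccccc2)C(C)(C)C)[C@@H](C2(CC(=C)COCc3ccc(OC)cc3)SCCCS2)[C@@H]1CN(C)C | intermediate
12 | C8 ketone: trans,trans lactone of 11 with a 3-(4-methoxybenzyloxymethyl)but-3-enoyl group on C7 | O=C1O[C@H](CO[Si](c2ccccc2)(c2ccccc2)C(C)(C)C)[C@@H](C(=O)CC(=C)COCc2ccc(OC)cc2)[C@@H]1CN(C)C | intermediate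
13 | (8R)-alcohol, dimethylamine as N–borane complex | O=C1O[C@H](CO[Si](c2ccccc2)(c2ccccc2)C(C)(C)C)[C@@H]([C@H](O)CC(=C)COCc2ccc(OC)cc2)[C@@H]1C[N+](C)(C)[BH3-] | intermediate
14 | (R)-2-methylbutanoic acid | CC[C@@H](C)C(O)=O | starting material
15 | (8R)-(R)-2-methylbutanoate of 13 | O=C1O[C@H](CO[Si](c2ccccc2)(c2ccccc2)C(C)(C)C)[C@@H]([C@H](OC(=O)[C@H](C)CC)CC(=C)COCc2ccc(OC)cc2)[C@@H]1C[N+](C)(C)[BH3-] | intermediate
16 | C5 primary alcohol (C8 ester, C14 PMB ether, N–borane) | O=C1O[C@H](CO)[C@@H]([C@H](OC(=O)[C@H](C)CC)CC(=C)COCc2ccc(OC)cc2)[C@@H]1C[N+](C)(C)[BH3-] | intermediate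
17 | (S)-4-benzyloxazolidin-2-one | O=C1N[C@@H](Cc2ccccc2)CO1 | starting material
18 | hex-5-enoyl chloride | C=CCCCC(Cl)=O | starting material
19 | (S)-4-benzyl-3-(hex-5-enoyl)oxazolidin-2-one | C=CCCCC(=O)N1[C@@H](Cc2ccccc2)COC1=O | intermediate
20 | C5 trifluoromethanesulfonate of 16 | O=C1O[C@H](COS(=O)(=O)C(F)(F)F)[C@@H]([C@H](OC(=O)[C@H](C)CC)CC(=C)COCc2ccc(OC)cc2)[C@@H]1C[N+](C)(C)[BH3-] | intermediate (not isolated)
21 | sodium Z-enolate of 19 | [Na]O/C(=C\CCC=C)N1[C@@H](Cc2ccccc2)COC1=O | intermediate (not isolated)
22 | (4R)-alkylated imide, C5 joined to the α-carbon of the hexenoyl oxazolidinone | O=C1O[C@H](C[C@H](C(=O)N2[C@@H](Cc3ccccc3)COC2=O)CCC=C)[C@@H]([C@H](OC(=O)[C@H](C)CC)CC(=C)COCc2ccc(OC)cc2)[C@@H]1C[N+](C)(C)[BH3-] | intermediate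
23 | (4R)-C15 alcohol, acyclic diene, N–borane | O=C1O[C@H](C[C@H](CO)CCC=C)[C@@H]([C@H](OC(=O)[C@H](C)CC)CC(=C)COCc2ccc(OC)cc2)[C@@H]1C[N+](C)(C)[BH3-] | intermediate
24 | dimethylammonium tosylate of the diene | O=C1O[C@H](C[C@H](CO)CCC=C)[C@@H]([C@H](OC(=O)[C@H](C)CC)CC(=C)COCc2ccc(OC)cc2)[C@@H]1C[NH+](C)C.Cc1ccc(cc1)S(=O)(=O)[O-] | intermediate (not isolated)
25 | ten-membered ring, ring-cis C1=C10, C14 PMB ether, C15 alcohol, C13 dimethylamine | O=C1O[C@@H]2C[C@H](CO)CC/C=C(/COCc3ccc(OC)cc3)C[C@@H](OC(=O)[C@H](C)CC)[C@H]2[C@@H]1CN(C)C | intermediate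
26 | C14 allylic alcohol / C15 alcohol diol | O=C1O[C@@H]2C[C@H](CO)CC/C=C(/CO)C[C@@H](OC(=O)[C@H](C)CC)[C@H]2[C@@H]1CN(C)C | intermediate
27 | C14 enal | O=C1O[C@@H]2C[C@H](CO)CC/C=C(/C=O)C[C@@H](OC(=O)[C@H](C)CC)[C@H]2[C@@H]1CN(C)C | intermediate
28 | C14 carboxylic acid | O=C1O[C@@H]2C[C@H](CO)CC/C=C(/C(O)=O)C[C@@H](OC(=O)[C@H](C)CC)[C@H]2[C@@H]1CN(C)C | intermediate
29 | C14 methyl ester, C13 trimethylammonium iodide | O=C1O[C@@H]2C[C@H](CO)CC/C=C(/C(=O)OC)C[C@@H](OC(=O)[C@H](C)CC)[C@H]2[C@@H]1C[N+](C)(C)C.[I-] | intermediate (not isolated)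
30 | CNP0141952.3: (4R,6R,7S,8R) trans-fused α-methylene lactone, (E)-C1=C10 methyl enoate, C15 hydroxymethyl, C8 (R)-2-methylbutanoate | C=C1C(=O)O[C@@H]2C[C@H](CO)CC/C=C(/C(=O)OC)C[C@@H](OC(=O)[C@H](C)CC)[C@@H]12 | target

Total steps: 16. Longest linear sequence: 14 steps (3 to 30 through steps 2–8 and 10–16).

Steps most likely to fail

Step 4. The hindered, strongly basic 2-alkyl-dithiane anion may deprotonate the butenolide at C6 or attack its carbonyl instead of C7. The fallback replaces the cyclic dithiane by the softer, less basic bis(phenylthio)acetal anion, a known partner for this tandem addition. It sets out from 4 and 2. Lithiated bis(phenylthio)methane would be alkylated with 4 to give 3-(chloromethyl)-1,1-bis(phenylthio)but-3-ene F1, and the chloride displaced with sodium 4-methoxybenzyl oxide to give 3-(4-methoxybenzyloxymethyl)-1,1-bis(phenylthio)but-3-ene F2. F2 would be lithiated (n-BuLi, THF, −78 °C), added to 2 and the enolate trapped with 8 to give the bis(phenylthio)acetal lactone F3. Hydrolysis of F3 with PhI(OCOCF3)2 in wet MeCN rejoins the route at 12.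

Step 12. Intermolecular metathesis of the terminal olefin (oligomerisation) may outrun closure onto the hindered 1,1-disubstituted olefin. The fallback swaps the order of deprotection and closure so that the ring is closed on the free C14 allylic alcohol, where the hydroxyl assists engagement of the hindered olefin and the bulky anisyl group is gone. It sets out from 23: acid methanolysis gives 24, DDQ on this salt removes the PMB group to give the acyclic C14/C15 diol diene F4, and metathesis of F4 as its tosylate with the same ruthenium carbene rejoins the route at 26.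

Step 10. Displacement at the β-acyloxy primary carbon may be slow, letting elimination or O-alkylation of the enolate compete. The fallback switches to a hydrazone azaenolate, a more nucleophilic carbon nucleophile, and a primary iodide. It sets out from 16: Appel iodination (I2, PPh3, imidazole) gives the C5 iodide F5. Hex-5-enal is condensed with (R)-1-amino-2-(methoxymethyl)pyrrolidine to the RAMP hydrazone F6, deprotonated with LiN(iPr)2 and alkylated with F5 at −100 to −78 °C to give the (4R)-alkylated hydrazone F7. Aqueous oxalic acid frees the (4R)-C15 aldehyde F8, and NaBH4 reduction rejoins the route at 23.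

Further compounds
F1 | step 4 | 3-(chloromethyl)-1,1-bis(phenylthio)but-3-ene | C=C(CCl)CC(Sc1ccccc1)Sc1ccccc1
F2 | step 4 | 3-(4-methoxybenzyloxymethyl)-1,1-bis(phenylthio)but-3-ene | C=C(COCc1ccc(OC)cc1)CC(Sc1ccccc1)Sc1ccccc1
F3 | step 4 | trans,trans lactone as 11 with a bis(phenylthio)acetal at C8 | O=C1O[C@H](CO[Si](c2ccccc2)(c2ccccc2)C(C)(C)C)[C@@H](C(CC(=C)COCc2ccc(OC)cc2)(Sc2ccccc2)Sc2ccccc2)[C@@H]1CN(C)C
F4 | step 12 | acyclic C14/C15 diol diene, free amine | O=C1O[C@H](C[C@H](CO)CCC=C)[C@@H]([C@H](OC(=O)[C@H](C)CC)CC(=C)CO)[C@@H]1CN(C)C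
F5 | step 10 | C5 iodide of 16 (N–borane) | O=C1O[C@H](CI)[C@@H]([C@H](OC(=O)[C@H](C)CC)CC(=C)COCc2ccc(OC)cc2)[C@@H]1C[N+](C)(C)[BH3-]
F6 | step 10 | hex-5-enal RAMP hydrazone | C=CCCC/C=N/N1CCC[C@@H]1COC
F7 | step 10 | (4R)-alkylated RAMP hydrazone | O=C1O[C@H](C[C@H](/C=N/N2CCC[C@@H]2COC)CCC=C)[C@@H]([C@H](OC(=O)[C@H](C)CC)CC(=C)COCc2ccc(OC)cc2)[C@@H]1C[N+](C)(C)[BH3-]
F8 | step 10 | (4R)-C15 aldehyde (N–borane) | O=C1O[C@H](C[C@H](C=O)CCC=C)[C@@H]([C@H](OC(=O)[C@H](C)CC)CC(=C)COCc2ccc(OC)cc2)[C@@H]1C[N+](C)(C)[BH3-]
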